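Neighbour flasks of the same charge are read at 12 h and 2.0 d, but the questions here concern this flask at 30 h.

electrophile 39 mM; buffer base 117 mM; buffer acid 3.90 mM; gas 3.0 mM (held); time 30 h
1. part of the electrophile that has reacted at 30 h
2. pH of the solution at 30 h
- acid is the free proton; pH is minus the decimal logarithm of its molar concentration
- at the start none of nucleophile is dissolved
- run time (flask): 30 h

In this flask the electrophile reacts with dissolved nucleophile, which the held gas replaces, and each turnover frees one acid. The rate of that step is its constant, 8.1 M⁻¹ h⁻¹, times both concentrations, so the first task is to find which of them moves. First-order rate constants, each with its half-life, form a small table: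

- renewal of nucleophile from the gas: 32 h⁻¹, half-life 1.30 min;
- loss of nucleophile to the electrophile as charged: 0.316 h⁻¹, half-life 2.2 h;
- loss of electrophile to nucleophile at saturation: 0.0243 h⁻¹, half-life 28.5 h.

Reading the first row against the second, renewal is 101 times faster, so supply and loss balance at 2.97 mM of nucleophile, close to the 3.0 mM of saturation. The nucleophile therefore stays nearly constant and the step is pseudo-first-order in the electrophile. The last row then gives the quantity to carry: k′, the step's rate constant times the saturation concentration.

The electrophile left falls as exp(−k′t), and 30 h lies near the half-life, so 51.8% should have reacted, about half of the charge. That frees 20.2 mM of acid. If the buffer base takes it up, the ratio of buffer base to buffer acid falls from 30.0 to 4.02, and the pH falls by 0.873.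

The forecast gives 51.3% (50% to 53%), a little less than this reckoning, and pH 7.83 (7.79 to 7.87), on the ground that “Gas transfer is about a hundred times faster than consumption”.

The simulated flask gives 51.5% reacted at 30 h and pH 7.83.

    gas ⇌ nucleophile, rate k1*(csat - [nucleophile]) (k1 = 32 h⁻¹, csat = 3.0 mM)
    protonated nucleophile ⇌ nucleophile + acid, settled at all times (K2 = 5.0 × 10⁻⁸ M)
    electrophile + nucleophile → acid + target + leaving group (k3 = 8.1 M⁻¹ h⁻¹)
    buffer acid ⇌ buffer base + acid, settled at all times (K4 = 6.3 × 10⁻⁸ M)
    target → over-reaction product (k5 = 0.012 h⁻¹)

At 10.3 h the nucleophile in this flask has a half-life of 2.8 h against the electrophile, much longer than the 1.30 min of its renewal. At 30.0 h the nucleophile reads 2.99 mM, and the electrophile stands at 49% of its charge. For the neighbour flask read at 2.0 d, k′ gives 68.9% reacted, and that flask reads 68.6%.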